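**Retrosynthetic overview**

1. Target 26 is a (2R)-2',6'-dihydroxyflavanone held as its C4–O2' hemiketal (ring D); opening the hemiketal and masking C4 as a dimethyl ketal leads back to the B-ring bis-silyl ether 23.
2. The strategy rests on ring C (O1–C2–C3–C4–C4a–C8a): it is the formal [4+2] adduct of the ring-A unit O1–C8a–C4a–C4, with C4 at the ketone oxidation level, and the styrene carbons C2/C3 of ring B. Cutting C3–C4 and O1–C2 gives orthoester 17 and styrene 20.
3. 17 comes from 5-methoxyresorcinol 1: two directed metalations place prenyl (between the two MOM ethers) and bromine (between OMOM and OMe) before any alkene-sensitive electrophile is needed, prenal closes the dimethylpyran ring at the only free carbon, and Br is exchanged for C(OMe)3 with tetramethyl orthocarbonate.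
4. 20 comes from 2,6-dihydroxybenzaldehyde 18 by silylation and Wittig methylenation.
5. Ring order: ring A (given) → dimethylpyran ring (step 5) → ring C (step 11) → ring D (step 13).

Key step: step 11

Assumptions: flavanone numbering is used for 21–26 (O1, C2, C3, C4, C4a, C5–C8, C8a; B-ring atoms primed), and "prenyl" means 3-methylbut-2-en-1-yl. Which enantiomer of the acid catalyst gives (2R) cannot be predicted; a first run settles the choice. The catalyst, called IDPi below, is the imidodiphosphorimidate acid built from two homochiral 3,3'-bis(4-tert-butylphenyl)-1,1'-binaphthalene-2,2'-diyl phosphorus units joined through nitrogen, each phosphorus carrying a P=N–SO2CF3 group.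

**Step 1**
Reactants: 1 5-methoxyresorcinol (5-methoxybenzene-1,3-diol)
Product: 2 1-methoxy-3,5-bis(methoxymethoxy)benzene
Conditions: MOMCl, i-Pr2NEt, CH2Cl2, 0 °C to rt
Reagents that add atoms: chloromethyl methyl ether (MOMCl), COCCl
Why: Williamson-type O-alkylation of both phenols with the reactive α-chloro ether gives the bis-MOM ether, whose acetal oxygens direct the two metalations that follow.

**Step 2**
Reactants: 2 1-methoxy-3,5-bis(methoxymethoxy)benzene; 3 prenyl bromide (1-bromo-3-methylbut-2-ene)
Product: 5 5-methoxy-1,3-bis(methoxymethoxy)-2-prenylbenzene, via aryllithium 4 (not isolated)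
Conditions: n-BuLi, THF, 0 °C; then CuI (10 mol%), 3, −78 °C to rt
Reagents that add atoms: none
Why: Directed ortho-metalation removes the proton flanked by the two MOM ethers, the most strongly directed site, and the aryl metal is alkylated by the primary allylic bromide at its CH2 terminus to give the linear prenyl group.

**Step 3**
Reactants: 5 5-methoxy-1,3-bis(methoxymethoxy)-2-prenylbenzene
Product: 7 2-bromo-1-methoxy-3,5-bis(methoxymethoxy)-4-prenylbenzene, via aryllithium 6 (not isolated)
Conditions: s-BuLi, TMEDA, THF, −78 °C; then BrCl2C–CCl2Br, −78 °C to rt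
Reagents that add atoms: 1,2-dibromo-1,1,2,2-tetrachloroethane, BrC(Cl)(Cl)C(Cl)(Cl)Br
Why: Directed ortho-metalation at the only remaining ring C–H, between a MOM ether and the methoxy group, should be kinetically preferred at −78 °C over removal of the benzylic–allylic protons, and the aryllithium takes bromine from the positive-halogen donor so that no free electrophilic bromine meets the prenyl double bond.

**Step 4**
Reactants: 7 2-bromo-1-methoxy-3,5-bis(methoxymethoxy)-4-prenylbenzene
Product: 8 4-bromo-5-methoxy-2-prenylbenzene-1,3-diol
Conditions: HCl (3 M aq.), MeOH, 40 °C, short reaction time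
Reagents that add atoms: none
Why: Acid-catalysed transacetalisation with methanol removes both MOM groups, and at this mild acidity the prenyl group should not add to the neighbouring hydroxyls.

**Step 5**
Reactants: 8 4-bromo-5-methoxy-2-prenylbenzene-1,3-diol; 9 3-methylbut-2-enal (prenal)
Product: 11 6-bromo-5-methoxy-2,2-dimethyl-8-prenyl-2H-chromen-7-ol, via dienone 10 (not isolated)
Conditions: ethylenediammonium diacetate (EDDA, 10 mol%), PhMe, 110 °C
Reagents that add atoms: none
Why: Iminium-mediated Knoevenagel-type condensation at the single free ring carbon gives the ortho-quinone-methide dienone 10, which closes by oxa-6π electrocyclisation onto the adjacent oxygen, so only one chromene regioisomer can form and the hydroxyl between bromine and prenyl stays free.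

**Step 6**
Reactants: 11 6-bromo-5-methoxy-2,2-dimethyl-8-prenyl-2H-chromen-7-ol
Product: 12 (6-bromo-5-methoxy-2,2-dimethyl-8-prenyl-2H-chromen-7-yl)oxy-triisopropylsilane
Conditions: TIPSOTf, 2,6-lutidine, CH2Cl2, 0 °C to rt
Reagents that add atoms: triisopropylsilyl trifluoromethanesulfonate (TIPSOTf), CC(C)[Si](OS(=O)(=O)C(F)(F)F)(C(C)C)C(C)C
Why: O-silylation of the hindered phenol with the silyl triflate gives a triisopropylsilyl ether, which resists the oxygen-to-carbon silyl shift (retro-Brook rearrangement) of an ortho-metalated aryl silyl ether far better than a smaller silyl group and is later removed by fluoride without acid.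

**Step 7**
Reactants: 12 (6-bromo-5-methoxy-2,2-dimethyl-8-prenyl-2H-chromen-7-yl)oxy-triisopropylsilane; 13 tetramethyl orthocarbonate
Product: 16 triisopropyl-[5-methoxy-2,2-dimethyl-8-prenyl-6-(trimethoxymethyl)-2H-chromen-7-yl]oxysilane, via aryllithium 14 (not isolated), via arylmagnesium bromide 15 (not isolated)
Conditions: t-BuLi (2.1 equiv), Et2O, −78 °C; MgBr2·OEt2, −78 to 0 °C; 13 (3 equiv), PhMe, 60 °C; aq. NaHCO3 work-up, Et3N-deactivated silica
Reagents that add atoms: none
Why: Bromine–lithium exchange and transmetalation give an aryl Grignard reagent that replaces one methoxy group of the orthocarbonate by magnesium-assisted ionisation (Tschitschibabin orthoester synthesis, the orthocarbonate counterpart of the Bodroux–Chichibabin aldehyde synthesis), a second substitution being blocked by the two ortho substituents of the aryl group.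

**Step 8**
Reactants: 16 triisopropyl-[5-methoxy-2,2-dimethyl-8-prenyl-6-(trimethoxymethyl)-2H-chromen-7-yl]oxysilane
Product: 17 5-methoxy-2,2-dimethyl-8-prenyl-6-(trimethoxymethyl)-2H-chromen-7-ol (ring-A ortho-hydroxyaryl orthoester)
Conditions: TBAF, THF, 0 °C; cold aq. NaHCO3 work-up, drying over K2CO3, used at once
Reagents that add atoms: none
Why: Fluoride-induced cleavage of the aryl silyl ether runs under basic conditions in which an orthoester is inert, and the cold, mildly basic work-up returns the phenol without exposing the orthoester to acid.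

**Step 9**
Reactants: 18 2,6-dihydroxybenzaldehyde
Product: 19 2,6-bis(tert-butyldimethylsilyloxy)benzaldehyde
Conditions: TBSCl, imidazole, DMF, rt
Reagents that add atoms: tert-butyldimethylsilyl chloride (TBSCl), CC(C)(C)[Si](C)(C)Cl
Why: Imidazole-promoted O-silylation converts both phenols into silyl ethers that tolerate the ylide of the next step and later act as the two ortho donors of the styrene.

**Step 10**
Reactants: 19 2,6-bis(tert-butyldimethylsilyloxy)benzaldehyde
Product: 20 2,6-bis(tert-butyldimethylsilyloxy)styrene
Conditions: Ph3PCH3Br, n-BuLi, THF, 0 °C; then 19, 0 °C to rt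
Reagents that add atoms: methyltriphenylphosphonium bromide, C[P+](c1ccccc1)(c1ccccc1)c1ccccc1.[Br-]
Why: Wittig methylenation with the non-stabilised ylide converts the hindered aldehyde into the terminal alkene under non-acidic conditions that leave the aryl silyl ethers intact.

**Step 11**
Reactants: 17 5-methoxy-2,2-dimethyl-8-prenyl-6-(trimethoxymethyl)-2H-chromen-7-ol; 20 2,6-bis(tert-butyldimethylsilyloxy)styrene
Product: 23 (2R)-2-[2,6-bis(tert-butyldimethylsilyloxy)phenyl]-4,4,5-trimethoxy-8,8-dimethyl-10-prenyl-3,4-dihydro-2H,8H-pyrano[3,2-g]chromene (flavanone 4,4-dimethyl ketal), via dimethoxycarbenium ion 21 (not isolated), via benzylic cation 22 (not isolated)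
Conditions: IDPi acid (5 mol%, enantiomer matched to the required 2R configuration), 20 (1.5 equiv), 5 Å MS, PhMe, −60 °C
Reagents that add atoms: none
Why: Proposed new method: the acid protonates one methoxy group of orthoester 17, methanol leaves (taken up by the sieves) and the aryl dimethoxycarbenium ion 21, the O-protonated form of a ketene-acetal ortho-quinone methide, stays as a contact ion pair with the confined chiral anion; the unsubstituted terminus of styrene 20 attacks C4 to give benzylic cation 22, stabilised by the two ortho silyloxy groups, and the phenol oxygen closes ring C at C2 by 6-endo capture of that cation (an asynchronous polar [4+2]), the released proton turning the catalyst over. The closest known reaction types are the chiral phosphoric and imidodiphosphoric acid-catalysed [4+2] cycloadditions of ortho-quinone methides, generated from ortho-hydroxybenzyl alcohols, with styrenes to 2-arylchromans, and the Lewis-acid-mediated addition of orthoesters to electron-rich alkenes through dialkoxycarbenium ions; new here is the orthoester as the quinone-methide source, so that C4 arrives at the ketone oxidation level. The single new stereocentre C2 is set by the chiral anion, which is hydrogen-bonded to the phenol O–H and shields one face of the styrene in the C–C bond-forming event, ring closure following before the benzylic cation can rotate; the (2R) sense is catalyst-controlled and has to be matched to the catalyst enantiomer. Regiochemistry needs the CH2 terminus to bond to C4, which the 2,6-dioxygenated benzylic cation secures, and chemoselectivity needs orthoester ionisation to outrun protonation of the prenyl and chromene double bonds, which its far lower acidity demand at −60 °C should secure. The product carries C4 as a dimethyl ketal, so no enolisable ketone is present and ring C cannot reopen by a retro-oxa-Michael path.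

**Step 12**
Reactants: 23 (2R)-flavanone 4,4-dimethyl ketal bis-silyl ether
Product: 24 (2R)-2-(2,6-dihydroxyphenyl)-4,4,5-trimethoxy-8,8-dimethyl-10-prenyl-3,4-dihydro-2H,8H-pyrano[3,2-g]chromene
Conditions: TBAF, AcOH (1:1), THF, 0 °C
Reagents that add atoms: none
Why: Fluoride-mediated desilylation buffered with acetic acid removes both aryl silyl ethers while the phenols stay protonated, which avoids phenoxide-driven opening of ring C at the benzylic C2–O1 bond and leaves the C2 centre untouched.

**Step 13**
Reactants: 24 (2R)-2',6'-dihydroxyflavanone 4,4-dimethyl ketal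
Product: 26 target hemiketal (2R,4R): flavanone 25 closed between O2' and C4 with OH on C4, via open flavanone 25 (not isolated)
Conditions: pyridinium p-toluenesulfonate (cat.), THF/H2O, rt
Reagents that add atoms: water, O
Why: Acid-catalysed ketal hydrolysis through the ring-A-stabilised oxocarbenium ion gives flavanone 25, whose 2'-hydroxyl adds to the C4 carbonyl once ring B is axial (intramolecular hemiketalisation closing the six-membered ring D), and C4 is set by substrate control because the oxygen bridge can span C2 and C4 on one face only, so (2R) enforces (4R).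

**Compound list**

1 | 5-methoxyresorcinol (5-methoxybenzene-1,3-diol) | COc1cc(O)cc(O)c1 | starting material
2 | 1-methoxy-3,5-bis(methoxymethoxy)benzene | COCOc1cc(OC)cc(OCOC)c1 | intermediate
3 | prenyl bromide (1-bromo-3-methylbut-2-ene) | CC(C)=CCBr | starting material
4 | 2-lithio-5-methoxy-1,3-bis(methoxymethoxy)benzene | COCOc1cc(OC)cc(OCOC)c1[Li] | intermediate
5 | 5-methoxy-1,3-bis(methoxymethoxy)-2-prenylbenzene | COCOc1cc(OC)cc(OCOC)c1CC=C(C)C | intermediate
6 | 2-lithio-1-methoxy-3,5-bis(methoxymethoxy)-4-prenylbenzene | COCOc1cc(OC)c([Li])c(OCOC)c1CC=C(C)C | intermediate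
7 | 2-bromo-1-methoxy-3,5-bis(methoxymethoxy)-4-prenylbenzene | COCOc1cc(OC)c(Br)c(OCOC)c1CC=C(C)C | intermediate
8 | 4-bromo-5-methoxy-2-prenylbenzene-1,3-diol | COc1cc(O)c(CC=C(C)C)c(O)c1Br | intermediate
9 | 3-methylbut-2-enal (prenal) | CC(C)=CC=O | starting material
10 | 4-bromo-3-hydroxy-5-methoxy-6-(3-methylbut-2-en-1-ylidene)-2-prenylcyclohexa-2,4-dien-1-one (ortho-quinone-methide dienone) | O=C1C(CC=C(C)C)=C(O)C(Br)=C(OC)C1=CC=C(C)C | intermediate
11 | 6-bromo-5-methoxy-2,2-dimethyl-8-prenyl-2H-chromen-7-ol | COc1c(Br)c(O)c(CC=C(C)C)c2OC(C)(C)C=Cc12 | intermediate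
12 | triisopropylsilyl ether of 11 | COc1c(Br)c(O[Si](C(C)C)(C(C)C)C(C)C)c(CC=C(C)C)c2OC(C)(C)C=Cc12 | intermediate
13 | tetramethyl orthocarbonate | COC(OC)(OC)OC | starting material
14 | 6-lithio derivative of 12 (aryllithium) | COc1c([Li])c(O[Si](C(C)C)(C(C)C)C(C)C)c(CC=C(C)C)c2OC(C)(C)C=Cc12 | intermediate
15 | arylmagnesium bromide from 14 | COc1c([Mg]Br)c(O[Si](C(C)C)(C(C)C)C(C)C)c(CC=C(C)C)c2OC(C)(C)C=Cc12 | intermediate
16 | triisopropyl-[5-methoxy-2,2-dimethyl-8-prenyl-6-(trimethoxymethyl)-2H-chromen-7-yl]oxysilane | COc1c(C(OC)(OC)OC)c(O[Si](C(C)C)(C(C)C)C(C)C)c(CC=C(C)C)c2OC(C)(C)C=Cc12 | intermediate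
17 | 5-methoxy-2,2-dimethyl-8-prenyl-6-(trimethoxymethyl)-2H-chromen-7-ol (ring-A orthoester) | COC(OC)(OC)c1c(O)c(CC=C(C)C)c2c(c1OC)C=CC(C)(C)O2 | intermediate
18 | 2,6-dihydroxybenzaldehyde | O=Cc1c(O)cccc1O | starting material
19 | 2,6-bis(tert-butyldimethylsilyloxy)benzaldehyde | O=Cc1c(O[Si](C)(C)C(C)(C)C)cccc1O[Si](C)(C)C(C)(C)C | intermediate
20 | 2,6-bis(tert-butyldimethylsilyloxy)styrene | C=Cc1c(O[Si](C)(C)C(C)(C)C)cccc1O[Si](C)(C)C(C)(C)C | intermediate
21 | aryl dimethoxycarbenium ion from 17 (paired with the catalyst anion) | COc1c([C+](OC)OC)c(O)c(CC=C(C)C)c2OC(C)(C)C=Cc12 | intermediate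
22 | benzylic cation after C3–C4 bond formation | COc1c(C(OC)(OC)C[CH+]c3c(O[Si](C)(C)C(C)(C)C)cccc3O[Si](C)(C)C(C)(C)C)c(O)c(CC=C(C)C)c2OC(C)(C)C=Cc12 | intermediate
23 | (2R)-2-[2,6-bis(tert-butyldimethylsilyloxy)phenyl]-4,4,5-trimethoxy-8,8-dimethyl-10-prenyl-3,4-dihydro-2H,8H-pyrano[3,2-g]chromene | COC1(OC)C[C@H](c2c(O[Si](C)(C)C(C)(C)C)cccc2O[Si](C)(C)C(C)(C)C)Oc2c1c(OC)c1c(c2CC=C(C)C)OC(C)(C)C=C1 | intermediate
24 | (2R)-2-(2,6-dihydroxyphenyl)-4,4,5-trimethoxy-8,8-dimethyl-10-prenyl-3,4-dihydro-2H,8H-pyrano[3,2-g]chromene | COC1(OC)C[C@H](c2c(O)cccc2O)Oc2c1c(OC)c1c(c2CC=C(C)C)OC(C)(C)C=C1 | intermediate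
25 | (2R)-2-(2,6-dihydroxyphenyl)-5-methoxy-8,8-dimethyl-10-prenyl-2,3-dihydro-4H,8H-pyrano[3,2-g]chromen-4-one (open flavanone) | O=C1C[C@H](c2c(O)cccc2O)Oc2c1c(OC)c1c(c2CC=C(C)C)OC(C)(C)C=C1 | intermediate
26 | CNP0170313.2, (2R,4R)-hemiketal of 25 bridged between O2' and C4 | COc1c2c(c(CC=C(C)C)c3c1[C@@]1(O)C[C@@H](O3)c3c(O)cccc3O1)OC(C)(C)C=C2 | target

**Route summary**

Total step count: 13. Longest linear sequence: 11 steps (steps 1–8 and 11–13 from 1); the styrene branch (steps 9–10) joins at step 11.

**Steps most likely to fail**

Step 11 (proposed new method). Several processes could defeat it: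
- methyl transfer out of the dimethoxycarbenium ion to methanol or the counter-anion, which drains the cation to the unreactive ester level;
- acid-induced addition of the free phenol across the neighbouring prenyl double bond;
- attack of the cation on the chromene or prenyl alkene in place of the styrene;
- weak facial discrimination if the ion pair is loose.

The fallback uses known flavonoid chemistry with resolution. It sets out from aryl bromide 12 and aldehyde 18 and comes back at target 26. Bromine–lithium exchange on 12 (through aryllithium 14) and acylation with N-methoxy-N-methylacetamide give the silylated acetophenone F1, and TBAF frees the 2'-hydroxyacetophenone F2. Aldehyde 18 is protected with MOMCl and i-Pr2NEt as 2,6-bis(methoxymethoxy)benzaldehyde F3. Claisen–Schmidt condensation of F2 with F3 (KOH, EtOH) gives the 2'-hydroxychalcone F4, and NaOAc in hot ethanol closes it by oxa-Michael addition to the racemic flavanone bis-MOM ether F5. HCl in methanol removes both MOM groups and the freed 2'-hydroxyl closes onto the ketone, giving 26 together with its (2S,4S) enantiomer F6. Preparative chromatography on a chiral stationary phase then separates 26.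

Step 7. The di-ortho-substituted aryl Grignard reagent may be too hindered to substitute the orthocarbonate, so that protonation of the aryl metal or slow silyl migration takes over. The fallback sets out from bromophenol 11 and comes back at orthoester 17, without a silyl group. Phenol 11 is deprotonated with MeMgBr and the bromide is exchanged with t-BuLi at −78 °C to give the O-bromomagnesio C-lithio arene F7. F7 is then heated with 13. The small magnesium phenoxide cannot undergo silyl migration, shields the carbanion less and can deliver the orthocarbonate by chelation. Basic work-up gives 17 directly, so steps 6 and 8 fall away.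

Step 8. The free ortho-hydroxyaryl orthoester may ionise by its own phenol or hydrolyse to the ester level during aqueous work-up and handling. The fallback sets out from 16 and comes back at 23, never isolating a free phenol. The fluoride desilylation of 16 is quenched in the flask with Me3SiCl in place of water, giving the trimethylsilyl ether F8, which is not acidic and can be filtered through basic alumina. F8 then enters step 11 in place of 17: the methanol released on ionisation of the orthoester takes over the trimethylsilyl group under the acid catalyst, the phenol is unveiled in the flask, and the cycloaddition proceeds to 23.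

**Further compounds**

F1 | step 11 | 1-[5-methoxy-2,2-dimethyl-8-prenyl-7-(triisopropylsilyloxy)-2H-chromen-6-yl]ethanone | COc1c(C(C)=O)c(O[Si](C(C)C)(C(C)C)C(C)C)c(CC=C(C)C)c2OC(C)(C)C=Cc12
F2 | step 11 | 1-(7-hydroxy-5-methoxy-2,2-dimethyl-8-prenyl-2H-chromen-6-yl)ethanone | COc1c(C(C)=O)c(O)c(CC=C(C)C)c2OC(C)(C)C=Cc12
F3 | step 11 | 2,6-bis(methoxymethoxy)benzaldehyde | COCOc1cccc(OCOC)c1C=O
F4 | step 11 | (E)-2'-hydroxychalcone from F2 and F3 | COCOc1cccc(OCOC)c1/C=C/C(=O)c1c(O)c(CC=C(C)C)c2OC(C)(C)C=Cc2c1OC
F5 | step 11 | racemic flavanone bis-MOM ether | COCOc1cccc(OCOC)c1C1CC(=O)c2c(OC)c3C=CC(C)(C)Oc3c(CC=C(C)C)c2O1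
F6 | step 11 | (2S,4S) enantiomer of 26 | COc1c2c(c(CC=C(C)C)c3c1[C@]1(O)C[C@H](O3)c3c(O)cccc3O1)OC(C)(C)C=C2
F7 | step 7 | O-bromomagnesio C-lithio arene from 11 | COc1c([Li])c(O[Mg]Br)c(CC=C(C)C)c2OC(C)(C)C=Cc12
F8 | step 8 | trimethylsilyl ether of 17 | COc1c(C(OC)(OC)OC)c(O[Si](C)(C)C)c(CC=C(C)C)c2OC(C)(C)C=Cc12
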